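**Plan**

1. Cuts (germacrane numbering): C13–C11 and the acetate; the epoxide C5–O bond (back to a C4 silyl ether and a C5 mesylate); the ring bond C5–C6; the C8 ester; C7–C8; C1–C10.
2. Enabling feature: C6 is the γ-carbon of the butenolide ring (O–C12(=O)–C11=C7–C6) and C5 is its oxygen-bearing neighbour, so the C5–C6 bond of the ten-membered carbocycle C1–C10 is a vinylogous aldol bond between a 2-silyloxyfuran and an aldehyde.
3. Forward order: (S)-linalool supplies C1–C5; a propargyl unit adds C10, C9 and C8; a bromofuryl unit adds C7, C6, C11 and C12 and is oxidised to the bromobutenolide; its silyloxyfuran closes the ten-membered ring and returns the butenolide ring; the epoxide ring, the C1 ketone and C13 follow.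
4. Stereochemistry: C4 from (S)-linalool; C10 from (R)-but-3-yn-2-ol through a chiral allenylzinc reagent; C8 from a Corey–Bakshi–Shibata reduction; C5 and C6 in the ring closure, C5 being inverted when the epoxide closes.

Key step: step 14

Remark: positions are given in germacrane numbering (C1 ketone, C4–C5 epoxide, C6 lactone CH–O, C8 ester carbinol, C10 CH–CH3, C12 lactone C=O, C13 CH2OAc); C1 is carried as a triethylsilyl ether until the ring is closed, because a C1 ketone would sit three carbons from the furan and invite a six-membered closure; the (R)-mesylate is taken to give the (P)-allenylzinc reagent by anti SN2′ attack of zerovalent palladium.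

**Route**

Step 1
Reactants: 1 (S)-linalool
Product: 2 (S)-linalool triethylsilyl ether
Conditions: Et3SiOTf, 2,6-lutidine, CH2Cl2, −78 → 0 °C
Reagents that add atoms: triethylsilyl trifluoromethanesulfonate, CC[Si](CC)(CC)OS(=O)(=O)C(F)(F)F
Why: Silylation of a tertiary alcohol with a silyl triflate and a hindered pyridine base is routine and leaves the C4 stereocentre, taken from the chiral pool, untouched.

Step 2
Reactants: 2 (S)-linalool triethylsilyl ether
Product: 3 (4S)-4-methyl-4-(triethylsilyloxy)hex-5-enal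
Conditions: O3, CH2Cl2/MeOH, −78 °C, Sudan Red 7B end point; then Me2S, −78 °C → rt
Reagents that add atoms: ozone, [O-][O+]=O
Why: Selective ozonolysis, since ozone attacks the electron-rich trisubstituted alkene far faster than the hindered vinyl group on the quaternary silyloxy carbon, and the dye end point stops the reaction before the second alkene is touched.

Step 3
Reactants: 4 (R)-but-3-yn-2-ol
Product: 5 (R)-but-3-yn-2-yl methanesulfonate
Conditions: MsCl, Et3N, CH2Cl2, −78 → 0 °C
Reagents that add atoms: methanesulfonyl chloride, CS(=O)(=O)Cl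
Why: Mesylation (through sulfene) does not touch the C–O bond, so the propargylic configuration is retained for the following Marshall propargylation.

Step 4
Reactants: 3 (4S)-4-methyl-4-(triethylsilyloxy)hex-5-enal; 5 (R)-but-3-yn-2-yl methanesulfonate
Product: 7 (3S,4R,7S)-3,7-dimethyl-7-(triethylsilyloxy)non-8-en-1-yn-4-ol, via allenylzinc reagent 6 (not isolated)
Conditions: Pd(OAc)2 (5 mol%), PPh3 (5 mol%), Et2Zn (3 equiv), THF, −78 → −20 °C; aq NH4Cl; minor C1 epimer removed by chromatography
Reagents that add atoms: none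
Why: Marshall propargylation, in which zerovalent palladium displaces the mesylate anti SN2′, transmetalation gives allenylzinc 6, and its cyclic syn SE2′ addition to the aldehyde sets C10 as S from the reagent (net inversion of the propargylic centre) with the C1 carbinol anti to the methyl group; C1 is only a placeholder for the ketone.

Step 5
Reactants: 7 (3S,4R,7S)-3,7-dimethyl-7-(triethylsilyloxy)non-8-en-1-yn-4-ol
Product: 8 (3S,4R,7S)-3,7-dimethyl-4,7-bis(triethylsilyloxy)non-8-en-1-yne
Conditions: Et3SiCl, imidazole, 4-(dimethylamino)pyridine (cat.), CH2Cl2, 0 °C → rt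
Reagents that add atoms: chlorotriethylsilane, CC[Si](Cl)(CC)CC
Why: Standard silylation of a secondary alcohol masks C1, so that the later ring closure meets one electrophile only and both silyl ethers can fall together in step 16.

Step 6
Reactants: 8 (3S,4R,7S)-3,7-dimethyl-4,7-bis(triethylsilyloxy)non-8-en-1-yne
Product: 10 (3S,4R,7S)-3,7-dimethyl-4,7-bis(triethylsilyloxy)non-8-enal, via alkenylborane 9 (not isolated)
Conditions: (c-C6H11)2BH (1.1 equiv, from BH3·SMe2 and cyclohexene), THF, 0 °C; then 30% H2O2, pH 7 phosphate buffer, 0 °C → rt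
Reagents that add atoms: hydrogen peroxide, OO
Why: Anti-Markovnikov hydroboration of a terminal alkyne with a hindered dialkylborane is much faster than addition to the neopentyl-type vinyl group, and buffered oxidation of alkenylborane 9 gives the C8 aldehyde without touching C10.

Step 7
Reactants: 11 3,4-dibromofuran; 10 (3S,4R,7S)-3,7-dimethyl-4,7-bis(triethylsilyloxy)non-8-enal
Product: 13 (3S,4R,7S)-1-(4-bromofuran-3-yl)-3,7-dimethyl-4,7-bis(triethylsilyloxy)non-8-en-1-ol as both C1 epimers (C8 of the target), via 4-bromo-3-furyllithium 12 (not isolated)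
Conditions: n-BuLi (1 equiv to 11), Et2O, −78 °C; then 10, −78 °C; aq NH4Cl
Reagents that add atoms: none
Why: Bromine–lithium exchange on 3,4-dibromofuran stops at the mono-lithio stage at −78 °C, and 1,2-addition of 12 to the aldehyde forms the C7–C8 bond; the C8 configuration is left open here and fixed in steps 8 and 9.

Step 8
Reactants: 13 (3S,4R,7S)-1-(4-bromofuran-3-yl)-3,7-dimethyl-4,7-bis(triethylsilyloxy)non-8-en-1-ol (epimers)
Product: 14 (3S,4R,7S)-1-(4-bromofuran-3-yl)-3,7-dimethyl-4,7-bis(triethylsilyloxy)non-8-en-1-one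
Conditions: Dess–Martin periodinane, NaHCO3, CH2Cl2, 0 °C → rt
Reagents that add atoms: none
Why: Dess–Martin oxidation of a hetero-benzylic alcohol is mild enough for the silyl ethers and the bromofuran, and C10 is β to the new carbonyl, so it cannot epimerise.

Step 9
Reactants: 14 (3S,4R,7S)-1-(4-bromofuran-3-yl)-3,7-dimethyl-4,7-bis(triethylsilyloxy)non-8-en-1-one
Product: 15 (1R,3S,4R,7S)-1-(4-bromofuran-3-yl)-3,7-dimethyl-4,7-bis(triethylsilyloxy)non-8-en-1-ol
Conditions: (S)-1-methyl-3,3-diphenyltetrahydro-1H,3H-pyrrolo[1,2-c][1,3,2]oxazaborole ((S)-Me-CBS, 20 mol%), catecholborane (1.8 equiv), toluene, −78 °C; then MeOH, aq NaHCO3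
Reagents that add atoms: none
Why: Corey–Bakshi–Shibata reduction of an aryl alkyl ketone, with the bromofuryl group as the large substituent, should give the 8R alcohol by analogy with acetophenone, and catecholborane at −78 °C spares the vinyl group.

Step 10
Reactants: 15 (1R,3S,4R,7S)-1-(4-bromofuran-3-yl)-3,7-dimethyl-4,7-bis(triethylsilyloxy)non-8-en-1-ol
Product: 18 3-bromo-4-[(1R,3S,4R,7S)-1-hydroxy-3,7-dimethyl-4,7-bis(triethylsilyloxy)non-8-enyl]furan-2(5H)-one, via dilithio furan 16 (not isolated), via furylboronate 17 (not isolated)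
Conditions: LiN(i-Pr)2 (2.3 equiv), THF, −78 °C; B(OMe)3, −78 → 0 °C; 30% H2O2, aq NaHCO3, 0 °C; then Et3N (cat.), CH2Cl2, rt
Reagents that add atoms: hydrogen peroxide, OO
Why: Bromine-directed α-lithiation of a 3-bromofuran (the C–H next to C–Br is the most acidic and the amide base is too weak for the other α-position), borylation and peroxide oxidation of the 2-furylboronate give the 2-hydroxyfuran, which tautomerises to the conjugated butenolide with its carbonyl (C12) next to C11–Br.

Step 11
Reactants: 18 3-bromo-4-[(1R,3S,4R,7S)-1-hydroxy-3,7-dimethyl-4,7-bis(triethylsilyloxy)non-8-enyl]furan-2(5H)-one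
Product: 19 (2S,5R,6S,8R)-8-(4-bromo-5-oxo-2,5-dihydrofuran-3-yl)-8-hydroxy-2,6-dimethyl-2,5-bis(triethylsilyloxy)octanal
Conditions: O3, CH2Cl2/MeOH, NaHCO3, −78 °C; then Me2S, −78 °C → rt
Reagents that add atoms: ozone, [O-][O+]=O
Why: Ozonolysis of the only electron-rich alkene left, since the tetrasubstituted bromobutenolide alkene is electron-poor and reacts far more slowly; the C5 aldehyde formed has no α-hydrogen and the senecioate is not yet present.

Step 12
Reactants: 19 (2S,5R,6S,8R)-8-(4-bromo-5-oxo-2,5-dihydrofuran-3-yl)-8-hydroxy-2,6-dimethyl-2,5-bis(triethylsilyloxy)octanal; 20 3-methylbut-2-enoyl chloride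
Product: 21 (1R,3S,4R,7S)-1-(4-bromo-5-oxo-2,5-dihydrofuran-3-yl)-3,7-dimethyl-8-oxo-4,7-bis(triethylsilyloxy)octyl 3-methylbut-2-enoate
Conditions: pyridine, 4-(dimethylamino)pyridine (cat.), CH2Cl2, 0 °C
Reagents that add atoms: none
Why: Acylation of the secondary C8 alcohol with the acid chloride under nucleophilic catalysis proceeds with retention, and pyridine is too weak a base to deconjugate the senecioate or enolise the butenolide.

Step 13
Reactants: 21 (1R,3S,4R,7S)-1-(4-bromo-5-oxo-2,5-dihydrofuran-3-yl)-3,7-dimethyl-8-oxo-4,7-bis(triethylsilyloxy)octyl 3-methylbut-2-enoate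
Product: 22 (1R,3S,4R,7S)-1-[4-bromo-5-(triisopropylsilyloxy)furan-3-yl]-3,7-dimethyl-8-oxo-4,7-bis(triethylsilyloxy)octyl 3-methylbut-2-enoate
Conditions: i-Pr3SiOTf (1.1 equiv), Et3N (3 equiv), CH2Cl2, −78 → −40 °C; pentane, quick filtration through Et3N-deactivated silica; used at once
Reagents that add atoms: triisopropylsilyl trifluoromethanesulfonate, CC(C)[Si](OS(=O)(=O)C(F)(F)F)(C(C)C)C(C)C
Why: Soft enolisation of a butenolide to the 2-silyloxyfuran, in which the γ-CH2 is by far the most acidic C–H, the aldehyde cannot enolise, and excess amine with a bulky silyl triflate at low temperature should keep the aldehyde from being activated early.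

Step 14
Reactants: 22 (1R,3S,4R,7S)-1-[4-bromo-5-(triisopropylsilyloxy)furan-3-yl]-3,7-dimethyl-8-oxo-4,7-bis(triethylsilyloxy)octyl 3-methylbut-2-enoate
Product: 23 (1R,4S,5S,6R,8R,10S)-11-bromo-5-hydroxy-8-(3-methylbut-2-enoyloxy)-1,4-bis(triethylsilyloxy)-13-norgermacr-7(11)-en-12,6-olide
Conditions: BF3·OEt2 (2 equiv), CH2Cl2, −78 °C, 22 added over 6 h to a final 1 mM; aq NaHCO3
Reagents that add atoms: none
Why: Proposed new method: BF3 binds the aldehyde, the only free carbonyl electrophile (no α-hydrogen; C1 is masked), the 2-silyloxyfuran attacks it through its free 5-position (C6 of the target, the γ-carbon of the dienolate) in an open transition state, and loss of the silyl group as i-Pr3SiF releases the butenolide. The closest known reaction type is the intermolecular BF3-mediated vinylogous Mukaiyama aldol addition of 2-silyloxyfurans, 3-bromo and 3,4-dihalo ones included, to aldehydes; closing a ten-membered carbocycle with it is new. The ring closes by 10-exo-trig attack on the carbonyl carbon, with the furan C6=C7 bond inside the new ring, and slow addition to about 1 mM should favour it over chain coupling. C5 is controlled by the quaternary C4 centre: with the C4–O bond anti to the forming bond (Felkin–Anh) and tether carbon C3 gauche, the BF3-bound oxygen should point outward over the C4 methyl group, which gives the 5S carbinol that step 16 inverts. C6 is controlled by C8: allylic strain against the C11 bromine holds the C8–H bond in the furan plane, and a ring without a syn-pentane contact between C5 and C9 then puts C5 on the furan face opposite C9, which is 6R. The step needs γ- over α-attack and a single electrophile; the bromine at C11 secures the first, the C1 silyl ether and the unreactive esters the second.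

Step 15
Reactants: 23 (1R,4S,5S,6R,8R,10S)-11-bromo-5-hydroxy-8-(3-methylbut-2-enoyloxy)-1,4-bis(triethylsilyloxy)-13-norgermacr-7(11)-en-12,6-olide
Product: 24 the C5 methanesulfonate of 23
Conditions: MsCl, Et3N, CH2Cl2, −40 → −10 °C
Reagents that add atoms: methanesulfonyl chloride, CS(=O)(=O)Cl
Why: Mesylation through sulfene reaches even the hindered C5 hydroxyl with retention, and the low temperature should keep the amine from removing the C6 proton.

Step 16
Reactants: 24 the C5 methanesulfonate of 23
Product: 26 (1R,4S,5R,6R,8R,10S)-11-bromo-4,5-epoxy-1-hydroxy-8-(3-methylbut-2-enoyloxy)-13-norgermacr-7(11)-en-12,6-olide, via C4 alkoxide 25 (not isolated)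
Conditions: Bu4NF (2.5 equiv, 1 M in THF), THF, −20 → 0 °C; aq NH4Cl
Reagents that add atoms: none
Why: Fluoride cleaves both triethylsilyl ethers, and the tertiary C4 alkoxide 25, born next to the mesylate, should displace it in a 3-exo-tet Williamson closure with inversion at C5 (5S to 5R), giving the cis-fused 4,5-epoxide of the target.

Step 17
Reactants: 26 (1R,4S,5R,6R,8R,10S)-11-bromo-4,5-epoxy-1-hydroxy-8-(3-methylbut-2-enoyloxy)-13-norgermacr-7(11)-en-12,6-olide
Product: 27 (4S,5R,6R,8R,10S)-11-bromo-4,5-epoxy-8-(3-methylbut-2-enoyloxy)-1-oxo-13-norgermacr-7(11)-en-12,6-olide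
Conditions: Dess–Martin periodinane, NaHCO3, CH2Cl2, 0 °C → rt
Reagents that add atoms: none
Why: Buffered Dess–Martin oxidation turns the C1 carbinol into the ketone under near-neutral conditions that spare the epoxide; C10 becomes α to a ketone only now, so it meets no strong base afterwards.

Step 18
Reactants: 27 (4S,5R,6R,8R,10S)-11-bromo-4,5-epoxy-8-(3-methylbut-2-enoyloxy)-1-oxo-13-norgermacr-7(11)-en-12,6-olide; 28 (tributylstannyl)methanol
Product: 29 (4S,5R,6R,8R,10S)-4,5-epoxy-13-hydroxy-8-(3-methylbut-2-enoyloxy)-1-oxogermacr-7(11)-en-12,6-olide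
Conditions: Pd(PPh3)4 (10 mol%), 28 (1.5 equiv), 1,4-dioxane, 90 °C
Reagents that add atoms: none
Why: Stille coupling, in which zerovalent palladium inserts into the activated C11–Br bond of the α-bromobutenolide and the stannane transfers its hydroxymethyl group under neutral conditions, installs C13.

Step 19
Reactants: 29 (4S,5R,6R,8R,10S)-4,5-epoxy-13-hydroxy-8-(3-methylbut-2-enoyloxy)-1-oxogermacr-7(11)-en-12,6-olide
Product: 30 CNP0220542.1
Conditions: Ac2O, pyridine, 4-(dimethylamino)pyridine (cat.), CH2Cl2, 0 °C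
Reagents that add atoms: acetic anhydride, CC(=O)OC(C)=O
Why: Acetylation of the primary allylic alcohol under nucleophilic catalysis is fast at 0 °C and should leave the epoxide, the butenolide and the C10 centre alone.

**Compound list**

1 | (S)-linalool | C=C[C@@](C)(O)CCC=C(C)C | starting material
2 | (S)-linalool triethylsilyl ether | C=C[C@@](C)(O[Si](CC)(CC)CC)CCC=C(C)C | intermediate
3 | (4S)-4-methyl-4-(triethylsilyloxy)hex-5-enal | O=CCC[C@](C)(O[Si](CC)(CC)CC)C=C | intermediate
4 | (R)-but-3-yn-2-ol | C#C[C@@H](C)O | starting material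
5 | (R)-but-3-yn-2-yl methanesulfonate | C#C[C@@H](C)OS(C)(=O)=O | intermediate
6 | (P)-buta-1,2-dienyl(ethyl)zinc, formed in the flask | CC([H])=[C@@]=C([H])[Zn]CC | intermediate
7 | (3S,4R,7S)-3,7-dimethyl-7-(triethylsilyloxy)non-8-en-1-yn-4-ol | C#C[C@H](C)[C@H](O)CC[C@](C)(O[Si](CC)(CC)CC)C=C | intermediate
8 | (3S,4R,7S)-3,7-dimethyl-4,7-bis(triethylsilyloxy)non-8-en-1-yne | C#C[C@H](C)[C@H](O[Si](CC)(CC)CC)CC[C@](C)(O[Si](CC)(CC)CC)C=C | intermediate
9 | dicyclohexyl[(1E,3S,4R,7S)-3,7-dimethyl-4,7-bis(triethylsilyloxy)nona-1,8-dienyl]borane, formed in the flask | C1CCCCC1B(C1CCCCC1)/C=C/[C@H](C)[C@H](O[Si](CC)(CC)CC)CC[C@](C)(O[Si](CC)(CC)CC)C=C | intermediate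
10 | (3S,4R,7S)-3,7-dimethyl-4,7-bis(triethylsilyloxy)non-8-enal | O=CC[C@H](C)[C@H](O[Si](CC)(CC)CC)CC[C@](C)(O[Si](CC)(CC)CC)C=C | intermediate
11 | 3,4-dibromofuran | Brc1cocc1Br | starting material
12 | (4-bromofuran-3-yl)lithium, formed in the flask | [Li]c1cocc1Br | intermediate
13 | (3S,4R,7S)-1-(4-bromofuran-3-yl)-3,7-dimethyl-4,7-bis(triethylsilyloxy)non-8-en-1-ol, both C1 epimers | OC(C[C@H](C)[C@H](O[Si](CC)(CC)CC)CC[C@](C)(O[Si](CC)(CC)CC)C=C)c1cocc1Br | intermediate
14 | (3S,4R,7S)-1-(4-bromofuran-3-yl)-3,7-dimethyl-4,7-bis(triethylsilyloxy)non-8-en-1-one | O=C(C[C@H](C)[C@H](O[Si](CC)(CC)CC)CC[C@](C)(O[Si](CC)(CC)CC)C=C)c1cocc1Br | intermediate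
15 | (1R,3S,4R,7S)-1-(4-bromofuran-3-yl)-3,7-dimethyl-4,7-bis(triethylsilyloxy)non-8-en-1-ol | O[C@H](C[C@H](C)[C@H](O[Si](CC)(CC)CC)CC[C@](C)(O[Si](CC)(CC)CC)C=C)c1cocc1Br | intermediate
16 | lithium alkoxide of 15 lithiated at the furan CH next to C–Br, formed in the flask | [Li]O[C@H](C[C@H](C)[C@H](O[Si](CC)(CC)CC)CC[C@](C)(O[Si](CC)(CC)CC)C=C)c1coc([Li])c1Br | intermediate
17 | dimethyl furan-2-ylboronate derived from 16 (lithium alkoxide), formed in the flask | [Li]O[C@H](C[C@H](C)[C@H](O[Si](CC)(CC)CC)CC[C@](C)(O[Si](CC)(CC)CC)C=C)c1coc(B(OC)OC)c1Br | intermediate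
18 | 3-bromo-4-[(1R,3S,4R,7S)-1-hydroxy-3,7-dimethyl-4,7-bis(triethylsilyloxy)non-8-enyl]furan-2(5H)-one | O[C@H](C[C@H](C)[C@H](O[Si](CC)(CC)CC)CC[C@](C)(O[Si](CC)(CC)CC)C=C)C1=C(Br)C(=O)OC1 | intermediate
19 | (2S,5R,6S,8R)-8-(4-bromo-5-oxo-2,5-dihydrofuran-3-yl)-8-hydroxy-2,6-dimethyl-2,5-bis(triethylsilyloxy)octanal | O[C@H](C[C@H](C)[C@H](O[Si](CC)(CC)CC)CC[C@](C)(O[Si](CC)(CC)CC)C=O)C1=C(Br)C(=O)OC1 | intermediate
20 | 3-methylbut-2-enoyl chloride | CC(C)=CC(=O)Cl | starting material
21 | (1R,3S,4R,7S)-1-(4-bromo-5-oxo-2,5-dihydrofuran-3-yl)-3,7-dimethyl-8-oxo-4,7-bis(triethylsilyloxy)octyl 3-methylbut-2-enoate | CC(C)=CC(=O)O[C@H](C[C@H](C)[C@H](O[Si](CC)(CC)CC)CC[C@](C)(O[Si](CC)(CC)CC)C=O)C1=C(Br)C(=O)OC1 | intermediate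
22 | (1R,3S,4R,7S)-1-[4-bromo-5-(triisopropylsilyloxy)furan-3-yl]-3,7-dimethyl-8-oxo-4,7-bis(triethylsilyloxy)octyl 3-methylbut-2-enoate | CC(C)=CC(=O)O[C@H](C[C@H](C)[C@H](O[Si](CC)(CC)CC)CC[C@](C)(O[Si](CC)(CC)CC)C=O)c1coc(O[Si](C(C)C)(C(C)C)C(C)C)c1Br | intermediate
23 | (1R,4S,5S,6R,8R,10S)-11-bromo-5-hydroxy-8-(3-methylbut-2-enoyloxy)-1,4-bis(triethylsilyloxy)-13-norgermacr-7(11)-en-12,6-olide | BrC1=C2[C@@H](OC1=O)[C@H](O)[C@@](C)(O[Si](CC)(CC)CC)CC[C@@H](O[Si](CC)(CC)CC)[C@@H](C)C[C@H]2OC(=O)C=C(C)C | intermediate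
24 | C5 methanesulfonate of 23 | BrC1=C2[C@@H](OC1=O)[C@H](OS(C)(=O)=O)[C@@](C)(O[Si](CC)(CC)CC)CC[C@@H](O[Si](CC)(CC)CC)[C@@H](C)C[C@H]2OC(=O)C=C(C)C | intermediate
25 | tetrabutylammonium C4 alkoxide of the desilylated C5 mesylate, formed in the flask | BrC1=C2[C@@H](OC1=O)[C@H](OS(C)(=O)=O)[C@@](C)([O-])CC[C@@H](O)[C@@H](C)C[C@H]2OC(=O)C=C(C)C.CCCC[N+](CCCC)(CCCC)CCCC | intermediate
26 | (1R,4S,5R,6R,8R,10S)-11-bromo-4,5-epoxy-1-hydroxy-8-(3-methylbut-2-enoyloxy)-13-norgermacr-7(11)-en-12,6-olide | BrC1=C2[C@@H](OC1=O)[C@H]1O[C@@]1(C)CC[C@@H](O)[C@@H](C)C[C@H]2OC(=O)C=C(C)C | intermediate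
27 | (4S,5R,6R,8R,10S)-11-bromo-4,5-epoxy-8-(3-methylbut-2-enoyloxy)-1-oxo-13-norgermacr-7(11)-en-12,6-olide | BrC1=C2[C@@H](OC1=O)[C@H]1O[C@@]1(C)CCC(=O)[C@@H](C)C[C@H]2OC(=O)C=C(C)C | intermediate
28 | (tributylstannyl)methanol | CCCC[Sn](CCCC)(CCCC)CO | starting material
29 | (4S,5R,6R,8R,10S)-4,5-epoxy-13-hydroxy-8-(3-methylbut-2-enoyloxy)-1-oxogermacr-7(11)-en-12,6-olide | OCC1=C2[C@@H](OC1=O)[C@H]1O[C@@]1(C)CCC(=O)[C@@H](C)C[C@H]2OC(=O)C=C(C)C | intermediate
30 | CNP0220542.1, the 13-acetate of 29 | CC(=O)OCC1=C2[C@@H](OC1=O)[C@H]1O[C@@]1(C)CCC(=O)[C@@H](C)C[C@H]2OC(=O)C=C(C)C | target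

**Step count and risks**

Total step count: 19. Longest linear sequence: 18 steps (steps 1, 2 and 4 to 19, from (S)-linalool).

Steps most likely to fail:

1. Step 14. Chains may couple with each other instead of closing, or the aldehyde and furan faces may pair the wrong way, so that the C5/C6 configuration is not the one drawn. The fallback makes the C5–C6 bond between two molecules and closes the ring at C7–C8 by known chemistry. It leaves the route at 8. Ozonolysis of the vinyl group alone (alkynes react far more slowly with ozone) would give ynal F1. 3,4-Dibromo-2-(triisopropylsilyloxy)furan F2 would be made from commercial 3,4-dibromofuran-2(5H)-one (the NaBH4 reduction product of mucobromic acid) with i-Pr3SiOTf/Et3N. F2 would add to F1 under BF3·OEt2 in the known intermolecular vinylogous Mukaiyama aldol manner, giving dibromobutenolide aldol adduct F3 after separation of diastereomers. Hydroboration of the alkyne with (c-C6H11)2BH and buffered H2O2 would give hydroxy aldehyde F4. A Nozaki–Hiyama–Kishi macrocyclisation (CrCl2, NiCl2 cat., DMF/THF, high dilution), in which the β-bromide of the butenolide is the one that adds to zerovalent nickel, would close the ten-membered ring to macrocyclic 5,8-diol F5. After separation of the C8 epimers, acylation of the less hindered C8 hydroxyl of the 8R isomer with 20 rejoins the route at 23.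

2. Step 16. Fluoride may remove the acidic C6 proton before or after desilylation, and the mesylate then leaves by E1cB to a γ-alkylidene butenolide; the freed C1 alkoxide may also attack the epoxide across the ring. The fallback avoids the sulfonate and the basic fluoride. It leaves the route at 23: HF·pyridine (THF/pyridine, 0 °C) would remove both silyl groups to give triol F6. Mitsunobu cyclodehydration (PPh3, diisopropyl azodicarboxylate, THF, 0 °C → rt) would then convert the 4,5-diol into the epoxide through the oxyphosphonium salt of the secondary C5 hydroxyl, with inversion at C5 and under neutral conditions; the lone C1 hydroxyl has no partner and should return unchanged. This rejoins the route at 26.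

3. Step 10. The C8 alkoxide may steer the base to the other furan α-position, or the furylboronate and hydroxyfuran may be over-oxidised by peroxide. The fallback oxidises the furan without an organolithium. It leaves the route at 15: photo-oxygenation (O2, hν, 5,10,15,20-tetraphenylporphyrin, i-Pr2NEt, CH2Cl2, −78 °C) would give γ-hydroxybutenolide F7, the amine opening the endoperoxide at the less hindered bridgehead C–H next to C–Br so that the carbonyl lies beside the brominated carbon. NaBH4 (MeOH, 0 °C, mild acid work-up) would reduce the open aldehyde form and relactonise, as in the reduction of mucobromic acid, to rejoin the route at 18.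

Further compounds
F1 | step 14 | ynal: (2S,5R,6S)-2,6-dimethyl-2,5-bis(triethylsilyloxy)oct-7-ynal | C#C[C@H](C)[C@H](O[Si](CC)(CC)CC)CC[C@](C)(O[Si](CC)(CC)CC)C=O
F2 | step 14 | 3,4-dibromo-2-(triisopropylsilyloxy)furan | CC(C)[Si](Oc1occ(Br)c1Br)(C(C)C)C(C)C
F3 | step 14 | dibromobutenolide aldol adduct (C5 carbinol, C1 and C4 triethylsilyl ethers, terminal alkyne) | BrC1=C(Br)[C@@H](OC1=O)[C@H](O)[C@@](C)(O[Si](CC)(CC)CC)CC[C@@H](O[Si](CC)(CC)CC)[C@@H](C)C#C
F4 | step 14 | hydroxy aldehyde (C8 aldehyde of F3) | BrC1=C(Br)[C@@H](OC1=O)[C@H](O)[C@@](C)(O[Si](CC)(CC)CC)CC[C@@H](O[Si](CC)(CC)CC)[C@@H](C)CC=O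
F5 | step 14 | macrocyclic 5,8-diol (23 without the senecioyl group) | BrC1=C2[C@@H](OC1=O)[C@H](O)[C@@](C)(O[Si](CC)(CC)CC)CC[C@@H](O[Si](CC)(CC)CC)[C@@H](C)C[C@H]2O
F6 | step 16 | triol (23 without both triethylsilyl groups) | BrC1=C2[C@@H](OC1=O)[C@H](O)[C@@](C)(O)CC[C@@H](O)[C@@H](C)C[C@H]2OC(=O)C=C(C)C
F7 | step 10 | γ-hydroxybutenolide (5-hydroxy derivative of 18, both lactol epimers) | O[C@H](C[C@H](C)[C@H](O[Si](CC)(CC)CC)CC[C@](C)(O[Si](CC)(CC)CC)C=C)C1=C(Br)C(=O)OC1O
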